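The readings come from a simulation for an exercise; noise was put on by code.

A one-step world, L plus Q to Z and nothing further, keeps its Z, but the north run did not: between 2.00 h and 4.00 h L stood at 31% and 30% while Z fell from 18% to 6%.

| flask | L | Q | remark | time |
|---|---|---|---|---|
| north-east | 0.80 M | 0.27 M | run made earlier |  |
| north | 0.80 M | 0.73 M | run made earlier |  |
| ash | 0.80 M | 0.400 M |  | 6.0 h |
| oak | 0.80 M | 0.500 M |  | 6.0 h |
| cedar | 0.80 M | 0.800 M |  | 6.0 h |
| elm | 0.80 M | 1.20 M |  | 6.0 h |

- north-east (time / h: Z / %, L / %): 0.500: 14, 79; 0.833: 16, 71; 1.33: 11, 72; 2.00: 11, 70; 4.00: 5, 68; 6.00: 2, 68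
- north (time / h: Z / %, L / %): 1.00: 32, 41; 2.00: 18, 31; 3.00: 10, 30; 4.00: 6, 30; 5.00: 0, 31; 6.00: 0, 30

(readings scatter by 1.5 percentage points)

- "hardly changes" means that all values lie within two and a half points (for a concentration: within two and a half percent of the largest)
- a step back or a flat step of under half a percent of the largest counts as no turn

- [Z] at the end for ash, oak, cedar, elm, in this order
- how the row runs (rises all the way / falls, then rises / hardly changes / rises, then falls / falls all the way)

I took that fall as a first-order decay and divided its logarithm by the elapsed time, which gave a reading of 0.549 h⁻¹ with the scatter of its two points, and from it I had the fade half-life, the time in which Z halves while L stands still, 1.26 h. Carried from the north reading at 2.00 h on to 6.0 h, this decay reckoned north at 2.00% of the L charged, or 0.0160 M, so I expected end values of that order in ash, oak, cedar and elm, which gave me a scale and not a row.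

The forecast gave 0.01 M, 0.013 M, 0.024 M and 0.014 M, a row that rises, then falls, and added: “All values are small and uncertain.”

The flasks gave 0.00716 M, 0.00853 M, 0.0109 M and 0.0106 M, a row that rises, then falls, with the turn at 0.94 M of Q; the shape was the forecast's, while for cedar the forecast stood higher than the result.

    Z + Q → D + E (k = 0.0200 M⁻¹ min⁻¹)
    Z → J (k = 0.0120 min⁻¹)
    E + Q → D + X (k = 0.0540 M⁻¹ min⁻¹)
    L + Q → D + Z (k = 0.0450 M⁻¹ min⁻¹)
    X + Q → D + G (k = 0.120 M⁻¹ min⁻¹)

In ash at 0.318 h, Z was made 2.46 times faster than it was used up, each step taken net, but at 6.0 h, when Q, the limiting reagent, stood at 0.0143% of its charge, making ran at 0.0133 of the rate of use. The fade half-life of 1.26 h takes the 7.13% of Z in ash at 3.00 h to 1.37% at 6.0 h, where ash held 0.896%, and it takes the 8.28% in oak to 1.59%, where oak held 1.07%.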